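The butenolide ring (O1, C2, C3, C4, C5) is cut at its lactone bond O1–C2, and C5, the sole stereocentre, is raised to a ketone. This works because C5 and the C2 carbonyl stand in a 1,4-relationship on the same side of the endocyclic C3=C4 bond, the very array left by oxidative cleavage of a furan substituted at positions 2, 3 and 4. In one operation a ketoreductase creates the C5–H bond in the (R) sense and the freed hydroxy acid ring-closes unaided. Its substrate is a tetrasubstituted alkene holding the 13-acetoxytridecyl ketone cis to a free carboxyl, beside methyl and a tert-butyl ester.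

Key step: step 7

Remarks on the chemistry (one line each)
- Numbering: the discussion numbers the lactone O1, C2 (carbonyl), C3 (methyl), C4 (carboxyl or ester), C5 (H and chain); the systematic names use 2,5-dihydrofuran numbering, where lactone C5 is position 2.
- Configuration: at the stereocentre the ranking is O1 > C4 > chain CH2 > H, which makes the drawn enantiomer (R).
- Name of the open-chain acid: C1–C4 plus thirteen methylenes make a heptadec-2-enoic acid with the acetoxy group on C17. At C3 tert-butoxycarbonyl (O,O,O) outranks the acyl group (O,O,C), so the isomer with ketone and carboxyl on the same side is (E), although the relationship that matters is cis.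
- Assumption: the keto acid of step 6 and its cyclic hemiketal are freely interconverting ring–chain tautomers. The isolated material should rest mainly in the closed form, is entered as the open acid, and is charged to the enzyme as the potassium carboxylate, the only form that has a ketone.

Step 1
Reactants: 1 1,14-tetradecanediol
Product: 2 14-hydroxytetradecyl acetate
Conditions: 1 (2 equiv), Ac2O (1 equiv), pyridine, DMAP (cat.), THF, 40 °C
Reagents that add atoms: acetic anhydride, CC(=O)OC(C)=O
Why: DMAP-catalysed O-acetylation of two remote, independent hydroxyls is statistical, so excess diol biases the outcome toward the monoester, which differs enough in polarity to be separated while unreacted 1 is recycled.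

Step 2
Reactants: 2 14-hydroxytetradecyl acetate
Product: 4 14-acetoxytetradecanoic acid, via aldehyde 3 (not isolated)
Conditions: TEMPO (cat.), PhI(OAc)2 (2.2 equiv), CH2Cl2–H2O, rt
Reagents that add atoms: water, O
Why: The oxoammonium-mediated TEMPO/PhI(OAc)2 oxidation takes the primary alcohol to aldehyde 3 and its hydrate on to the acid, under near-neutral conditions that leave the acetate alone.

Step 3
Reactants: 4 14-acetoxytetradecanoic acid; 5 Meldrum's acid (2,2-dimethyl-1,3-dioxane-4,6-dione)
Product: 6 5-(14-acetoxy-1-hydroxytetradecylidene)-2,2-dimethyl-1,3-dioxane-4,6-dione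
Conditions: DCC (1.1 equiv), DMAP (1.5 equiv), CH2Cl2, 0 °C → rt; filter, aq. KHSO4 wash
Reagents that add atoms: none
Why: Steglich-type carbodiimide/DMAP activation of the acid and C-acylation of the very acidic methylene of 5 is the standard entry to enolised acyl Meldrum's acids, and nothing in it affects the acetate.

Step 4
Reactants: 6 5-(14-acetoxy-1-hydroxytetradecylidene)-2,2-dimethyl-1,3-dioxane-4,6-dione
Product: 8 tert-butyl 16-acetoxy-3-oxohexadecanoate, via acylketene 7 (not isolated)
Conditions: tBuOH (5 equiv), toluene, 90 °C
Reagents that add atoms: tert-butanol, CC(C)(C)O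
Why: Thermal fragmentation of the acyl Meldrum's acid expels acetone and CO2 to give acylketene 7, which tert-butanol traps irreversibly (Meldrum's acid β-keto ester synthesis).

Step 5
Reactants: 8 tert-butyl 16-acetoxy-3-oxohexadecanoate; 9 chloroacetone
Product: 11 tert-butyl 2-(13-acetoxytridecyl)-4-methylfuran-3-carboxylate, via hydroxydihydrofuran 10 (not isolated)
Conditions: 9 (1.5 equiv), pyridine, rt → 55 °C; then PPTS (cat.), toluene, 50 °C
Reagents that add atoms: none
Why: In the Feist–Benary furan synthesis the enol of 8 adds through carbon to the ketone of 9, the enol oxygen displaces chloride to give 10, and loss of water aromatises; this order of events places methyl at furan C4 and leaves furan C5 with hydrogen.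

Step 6
Reactants: 11 tert-butyl 2-(13-acetoxytridecyl)-4-methylfuran-3-carboxylate
Product: 14 (E)-17-acetoxy-3-(tert-butoxycarbonyl)-2-methyl-4-oxoheptadec-2-enoic acid, via endoperoxide 12 (not isolated), via hydroxybutenolide 13 (not isolated)
Conditions: O2, tetraphenylporphyrin (cat.), hν (visible), CH2Cl2, −78 °C; then iPr2NEt (1.5 equiv), −78 → 0 °C; aq. citric acid
Reagents that add atoms: oxygen, O=O
Why: Singlet oxygen adds across furan C2 and C5 in a [4+2] cycloaddition to give 12, and because only the former furan C5 carries hydrogen the Kornblum–DeLaMare fragmentation can run one way only, making that carbon the carboxyl (lactone C2) and the chain-bearing carbon the hemiketal of 13, which opens to 14 with ketone and carboxyl still cis as in the furan ring.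

Step 7
Reactants: 14 (E)-17-acetoxy-3-(tert-butoxycarbonyl)-2-methyl-4-oxoheptadec-2-enoic acid
Product: 16 tert-butyl (2R)-2-(13-acetoxytridecyl)-4-methyl-5-oxo-2,5-dihydrofuran-3-carboxylate, via hydroxy acid 15 (not isolated)
Conditions: (R)-selective ketoreductase (purified), NADP+ (cat.), iPrOH (15 vol %), KH2PO4–K2HPO4 buffer (0.1 M, pH 7.2), 30 °C; then citric acid to pH 4, MTBE
Reagents that add atoms: none
Why: In the buffer 14 is present as the open carboxylate; the enzyme binds its ketone beside NADPH, the dihydronicotinamide passes hydride to one face of the carbonyl carbon (new C5–H bond) while an active-site acid protonates the oxygen, and the same enzyme restores NADPH by oxidising isopropanol to acetone. The closest known reaction type is the ketoreductase or alcohol dehydrogenase reduction of 4-oxo acids, 4-oxo-2-enoates and enones, where the γ-hydroxy acid derivative lactonises by itself. The one ring is closed by attack of the new C5 hydroxyl of 15 on the C2 carboxyl carbon, a 5-exo-trig acyl substitution with loss of water that forms O1–C2, is favoured by the cis placement across the tetrasubstituted C3=C4 bond and is completed at pH 4. C5 is the only stereocentre and 14 is achiral, so the (R) configuration is set by the catalyst alone: the binding pockets tell the slim unbranched chain from the branched alkenyl residue, and an (R)-selective member is taken from a panel that holds enzymes of both senses. The step needs carbonyl over alkene reduction and untouched esters: ketoreductases have no machinery for C=C reduction, the alkene is tetrasubstituted and shielded, the tert-butyl ester is too bulky for hydrolases, and a purified esterase-free preparation without thiol additives protects the primary acetate and the Michael acceptor. Excess isopropanol and the separation of neutral 16 from the aqueous phase pull the equilibrium forward, and the near-neutral pH keeps the C5–H of 16 from exchanging.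

Step 8
Reactants: 16 tert-butyl (2R)-2-(13-acetoxytridecyl)-4-methyl-5-oxo-2,5-dihydrofuran-3-carboxylate
Product: 17 (2R)-2-(13-acetoxytridecyl)-4-methyl-5-oxo-2,5-dihydrofuran-3-carboxylic acid (target)
Conditions: TFA–CH2Cl2 (1:4), 0 °C → rt
Reagents that add atoms: none
Why: Acid-catalysed alkyl–oxygen (AAL1) cleavage removes only the ester that can leave as a tert-butyl cation, the primary acetate and the lactone cannot ionise in this way, and without base the C5 stereocentre keeps its (R) configuration.

Compound list
1 | 1,14-tetradecanediol | OCCCCCCCCCCCCCCO | starting material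
2 | 14-hydroxytetradecyl acetate | CC(=O)OCCCCCCCCCCCCCCO | intermediate
3 | 14-oxotetradecyl acetate | CC(=O)OCCCCCCCCCCCCCC=O | intermediate
4 | 14-acetoxytetradecanoic acid | CC(=O)OCCCCCCCCCCCCCC(=O)O | intermediate
5 | Meldrum's acid (2,2-dimethyl-1,3-dioxane-4,6-dione) | CC1(C)OC(=O)CC(=O)O1 | starting material
6 | 5-(14-acetoxy-1-hydroxytetradecylidene)-2,2-dimethyl-1,3-dioxane-4,6-dione | CC(=O)OCCCCCCCCCCCCCC(O)=C1C(=O)OC(C)(C)OC1=O | intermediate
7 | (14-acetoxytetradecanoyl)ketene | CC(=O)OCCCCCCCCCCCCCC(=O)C=C=O | intermediate
8 | tert-butyl 16-acetoxy-3-oxohexadecanoate | CC(=O)OCCCCCCCCCCCCCC(=O)CC(=O)OC(C)(C)C | intermediate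
9 | chloroacetone | CC(=O)CCl | starting material
10 | tert-butyl 2-(13-acetoxytridecyl)-4-hydroxy-4-methyl-4,5-dihydrofuran-3-carboxylate (racemic) | CC(=O)OCCCCCCCCCCCCCC1=C(C(=O)OC(C)(C)C)C(C)(O)CO1 | intermediate
11 | tert-butyl 2-(13-acetoxytridecyl)-4-methylfuran-3-carboxylate | CC(=O)OCCCCCCCCCCCCCc1occ(C)c1C(=O)OC(C)(C)C | intermediate
12 | tert-butyl 1-(13-acetoxytridecyl)-5-methyl-2,3,7-trioxabicyclo[2.2.1]hept-5-ene-6-carboxylate (racemic) | CC(=O)OCCCCCCCCCCCCCC12OOC(O1)C(C)=C2C(=O)OC(C)(C)C | intermediate
13 | tert-butyl 2-(13-acetoxytridecyl)-2-hydroxy-4-methyl-5-oxo-2,5-dihydrofuran-3-carboxylate (racemic ring tautomer of 14) | CC(=O)OCCCCCCCCCCCCCC1(O)OC(=O)C(C)=C1C(=O)OC(C)(C)C | intermediate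
14 | (E)-17-acetoxy-3-(tert-butoxycarbonyl)-2-methyl-4-oxoheptadec-2-enoic acid (ketone and carboxyl cis) | CC(=O)OCCCCCCCCCCCCCC(=O)/C(C(=O)OC(C)(C)C)=C(/C)C(=O)O | intermediate
15 | (2E,4R)-17-acetoxy-3-(tert-butoxycarbonyl)-4-hydroxy-2-methylheptadec-2-enoic acid | CC(=O)OCCCCCCCCCCCCC[C@@H](O)/C(C(=O)OC(C)(C)C)=C(/C)C(=O)O | intermediate
16 | tert-butyl (2R)-2-(13-acetoxytridecyl)-4-methyl-5-oxo-2,5-dihydrofuran-3-carboxylate | CC(=O)OCCCCCCCCCCCCC[C@H]1OC(=O)C(C)=C1C(=O)OC(C)(C)C | intermediate
17 | (2R)-2-(13-acetoxytridecyl)-4-methyl-5-oxo-2,5-dihydrofuran-3-carboxylic acid | CC(=O)OCCCCCCCCCCCCC[C@H]1OC(=O)C(C)=C1C(=O)O | target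

Total step count: 8. Longest linear sequence: 8 steps (1 → 17).

Steps most likely to fail

Step 7.
- What may go wrong: no panel member may accept a ketone flanked by a long chain and a tetrasubstituted alkene. Discrimination between the two carbonyl faces may be poor, the soap-like substrate may be poorly available to the enzyme, or residual esterase activity may strip the acetate.
- Fallback (small-molecule catalyst control on a neutral substrate): setting out from 14, alkylation of the carboxylate (MeI, KHCO3, DMF, rt) locks the open form as methyl (E)-17-acetoxy-3-(tert-butoxycarbonyl)-2-methyl-4-oxoheptadec-2-enoate F1.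
- Corey–Bakshi–Shibata reduction follows ((S)-2-methyl-CBS-oxazaborolidine, BH3·SMe2, toluene, −30 °C). The branched alkenyl residue plays the large group, so it should give methyl (2E,4R)-17-acetoxy-3-(tert-butoxycarbonyl)-4-hydroxy-2-methylheptadec-2-enoate F2.
- F2 lactonises with loss of methanol on gentle warming with catalytic PPTS, and the sequence comes back to the route at 16.

Step 5.
- What may go wrong: alkylation at carbon ahead of the aldol addition would move the methyl group to the wrong ring position. Quaternisation of pyridine may consume the chloroketone, dehydration may stall, or the acid finish may erode the tert-butyl ester.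
- Fallback (carbenoid annulation instead of condensation): setting out from 8, Regitz diazo transfer (4-acetamidobenzenesulfonyl azide, Et3N, MeCN) gives tert-butyl 16-acetoxy-2-diazo-3-oxohexadecanoate F3.
- Rh2(OAc)4-catalysed formal [3+2] cycloaddition with ethyl 1-propenyl ether joins the carbenoid carbon to the methyl-bearing nucleophilic alkene carbon, and the ketone oxygen closes on the oxocarbenium carbon. This gives tert-butyl 2-(13-acetoxytridecyl)-5-ethoxy-4-methyl-4,5-dihydrofuran-3-carboxylate F4.
- PPTS-catalysed elimination of ethanol (toluene, 60 °C) aromatises F4 and returns to the route at 11.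

Step 6.
- What may go wrong: the ester lowers the furan's reactivity toward singlet oxygen, so the cycloaddition may be sluggish. The endoperoxide may rearrange thermally before the base acts, and the amine may be photo-oxidised if it meets light and sensitiser.
- Fallback (two-stage ionic oxidation instead of photochemistry): setting out from 11, NBS with NaHCO3 in acetone–water at −15 °C attacks the free α-position, water adds at the other α-carbon and HBr is lost. The ring opens with retention of the cis geometry to tert-butyl (E)-16-acetoxy-3-oxo-2-(1-oxopropan-2-ylidene)hexadecanoate F5 (ketone and formyl cis).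
- Pinnick oxidation (NaClO2, NaH2PO4, 2-methyl-2-butene, tBuOH–H2O) then converts the formyl group into the carboxyl and rejoins the route at 14.

Further compounds
F1 | step 7 | methyl (E)-17-acetoxy-3-(tert-butoxycarbonyl)-2-methyl-4-oxoheptadec-2-enoate | CC(=O)OCCCCCCCCCCCCCC(=O)/C(C(=O)OC(C)(C)C)=C(/C)C(=O)OC
F2 | step 7 | methyl (2E,4R)-17-acetoxy-3-(tert-butoxycarbonyl)-4-hydroxy-2-methylheptadec-2-enoate | CC(=O)OCCCCCCCCCCCCC[C@@H](O)/C(C(=O)OC(C)(C)C)=C(/C)C(=O)OC
F3 | step 5 | tert-butyl 16-acetoxy-2-diazo-3-oxohexadecanoate | CC(=O)OCCCCCCCCCCCCCC(=O)C(=[N+]=[N-])C(=O)OC(C)(C)C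
F4 | step 5 | tert-butyl 2-(13-acetoxytridecyl)-5-ethoxy-4-methyl-4,5-dihydrofuran-3-carboxylate | CC(=O)OCCCCCCCCCCCCCC1=C(C(=O)OC(C)(C)C)C(C)C(OCC)O1
F5 | step 6 | tert-butyl (E)-16-acetoxy-3-oxo-2-(1-oxopropan-2-ylidene)hexadecanoate | CC(=O)OCCCCCCCCCCCCCC(=O)/C(C(=O)OC(C)(C)C)=C(/C)C=O
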